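At the first reading of the gamma run, 0.417 min after mixing, intermediate already stands at 37.3 % of the charge beside 9.6 % of product, so intermediate holds 0.413 of what is not yet product. Pooled over the last readings of gamma, epsilon and theta, that fraction reads 0.422, and this waiting share, intermediate as a fraction of all the charge not yet product, is the quantity to carry.

| setting | gamma | epsilon | theta | beta | maple | elm | oak | cedar |
|---|---|---|---|---|---|---|---|---|
| starting material | 30 mM | 30 mM | 30 mM | 45 mM | 30 mM | 30 mM | 30 mM | 30 mM |
| partner | 0.90 equiv | 0.90 equiv | 0.90 equiv | 0.90 equiv | 0.900 equiv | 0.900 equiv (fed, over 4.00 min) | 0.900 equiv | 0.900 equiv |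
| free catalyst | 0.12 mol% | 0.17 mol% | 0.26 mol% | 0.12 mol% | 0.12 mol% | 0.12 mol% | 0.12 mol% | 0.12 mol% |
| second catalyst | 2 mol% | 2 mol% | 2 mol% | 2 mol% | 2 mol% | 2 mol% | 2 mol% | 2 mol% |
| remark | run made earlier | run made earlier | run made earlier | run made earlier | a tube with plug flow, the mixed feed as stated, residence time 8.0 min | all but partner at the start; partner goes in evenly over 4.00 min, the run ends at 8.0 min | one stirred flow tank at steady state, fed with the mixture as stated, mean residence time 8.0 min | everything together in a closed stirred flask, run for 8.0 min |
| time |  |  |  |  | 8.0 min | 8.0 min |  | 8.0 min |

- gamma (time / min: intermediate / %, product / %): 0.417: 37.3, 9.6; 1.33: 31.2, 25.8; 2.00: 27.0, 34.8; 3.00: 23.2, 43.9; 5.00: 17.5, 56.5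
- epsilon (time / min: intermediate / %, product / %): 1.00: 33.9, 20.7; 2.00: 26.4, 35.4; 3.00: 24.3, 44.5; 4.00: 21.4, 51.9; 5.00: 18.5, 57.2
- theta (time / min: intermediate / %, product / %): 1.00: 33.7, 22.3; 2.00: 26.9, 35.3; 3.00: 23.2, 45.1; 4.00: 19.7, 52.2; 5.00: 18.5, 57.3
- beta (time / min: intermediate / %, product / %): 0.417: 32.9, 18.6; 1.33: 24.2, 45.0; 2.00: 18.6, 53.7; 3.00: 15.8, 63.2; 5.00: 11.9, 72.9

(standard deviation of a reading: 0.5 percentage points)

- the stated concentrations are those of everything mixed, before any reaction; amounts are the same in each set-up
- the feed brings no volume worth counting
- the earlier runs were made in a closed, stirred flask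

- the set-up with the highest amount of intermediate at the outlet or at the end, in percent of the starting material put in ("none" if the first two lie within 2 percentage points) (maple / elm / oak / cedar / none)
- amount of intermediate at the outlet or at the end, in percent of the starting material put in, maple
- amount of intermediate at the outlet or at the end, in percent of the starting material put in, elm
- amount of intermediate at the outlet or at the end, in percent of the starting material put in, oak
- amount of intermediate at the outlet or at the end, in percent of the starting material put in, cedar

In the middle of the runs, at 2.00 min, gamma holds 27.0 % intermediate and 34.8 % product, while theta, with twice the free catalyst, holds 26.9 % and 35.3 % at 2.00 min. The share reads 0.414 in gamma and 0.416 in theta, so the exchange between starting material and intermediate is taken as balanced at either loading, and the slow change is the climb of product. Towards the end the waiting pool shrinks as product grows, and the beta run, at 45 mM, reaches 72.9 % product at 5.00 min with a share that still reads 0.439.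

Intermediate at the end or outlet is thus reckoned as the waiting share times the fraction not yet product, so among these set-ups the one that has made the least product shows the most intermediate. The reckoning here commits to an order and no figures: oak works at its outlet concentrations throughout, elm holds partner back for a while, and maple repeats cedar, which gives oak, then elm, then maple and cedar together.

The forecast, holding that “free catalyst isn't rate-limiting”, names oak, with 21 % in oak, 16.8 % in elm, 14 % in maple and 14 % in cedar.

The flasks give oak first, with 20.7 % in oak, 16.8 % in elm, 14.1 % in maple and 14.1 % in cedar.

    partner + second catalyst + intermediate → second catalyst + product (k = 702 /M²/s)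
    starting material + free catalyst ⇌ free catalyst + intermediate (K = 0.750, k = 2590 /M/s)

In maple at 0.193 min, intermediate falls back 11 times faster than it goes on to product, and the onward step is there the rate-limiting step. At 8.00 min maple's 66.9 % of product gives, through the waiting share, 14.0 % of intermediate against the 14.1 % found. Intermediate in cedar has moved by 5 points from its value with partner at 0.696 equiv or at 1.17 equiv, other amounts and the time held. With 0.230 equiv of partner, the flask otherwise like maple ends at 20.5 % product, where the waiting share gives 33.5 % and the flask holds 34.1 %.

The readings are calculated on assumed constants.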